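The readings are simulated from invented constants; the scatter is artificial.

Slowness is the first thing in these runs: in Tuesday's flask, 51.5% of the X charged still stands after 72.0 h.

| flask | X | D | G | temperature | remark | time |
|---|---|---|---|---|---|---|
| Tuesday's | 0.10 M (fed, over 10 h) | 0.30 equiv | 18 mM (held) | 10 °C | run made earlier; the fed solution adds 0.25 times the starting volume |  |
| Sunday's | 0.10 M (fed, over 10 h) | 1.2 equiv | 18 mM (held) | 43 °C | run made earlier; the fed solution adds 0.25 times the starting volume |  |
| larch | 0.10 M (fed, over 10 h) | 0.600 equiv | 18 mM (held) | 55 °C | the fed solution adds 0.25 times the starting volume | 12 h |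
| birch | 0.10 M (fed, over 10 h) | 0.600 equiv | 18 mM (held) | 25 °C | the fed solution adds 0.25 times the starting volume | 12 h |
| elm | 0.10 M (fed, over 10 h) | 0.600 equiv | 18 mM (held) | −5 °C | the fed solution adds 0.25 times the starting volume | 12 h |

| run | time / h | L / % | X / % |
|---|---|---|---|
| Tuesday's | 12.0 | 0 | 92.8 |
| Tuesday's | 30.0 | 2.4 | 79.0 |
| Tuesday's | 40.0 | 3.4 | 70.6 |
| Tuesday's | 60.0 | 9.4 | 58.6 |
| Tuesday's | 72.0 | 17.3 | 51.5 |
| Sunday's | 1.33 | 0.1 | 8.7 |
| Sunday's | 4.00 | 0.4 | 12.4 |
| Sunday's | 5.00 | 2.5 | 11.8 |
| Sunday's | 10.0 | 5.8 | 11.9 |
| Sunday's | 15.0 | 4.3 | 0 |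

(standard deviation of a reading: 1 percentage point)

- amounts are per litre of the starting volume; all of the dose is in the solution fed
- the numbers in the tables scatter with a standard deviation of 1 percentage point
- at the start none of G is in solution
- percentages count the whole charge, also what has not yet gone in

- which flask leads in amount of L, in percent of the X charged ("all alike" within 1.5 percentage points) (larch / birch / elm / all alike)
- how much L is there at the end, in percent of the X charged: larch
- how much L is there at the end, in percent of the X charged: birch
- how much L is there at the end, in percent of the X charged: elm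

I work with f, the fraction of the charged X left, and not with the L made. Tuesday's flask has consumed 48.5% of its X at 72.0 h against 0.30 equiv of D, and its L reads 17.3%, close to the difference of 18.5%. Sunday's flask, with 1.2 equiv of D, reads X 0% and L 4.3%. So I take this rule: with c = 1 − f consumed and n the equivalents of D, L is the overrun c − n where c exceeds n, and otherwise a leak, roughly 5.05% of c on Sunday's last two readings.

After the feed, Tuesday's X falls first-order with k = 0.00981 /h. Sunday's X reads 11.9% at 10.0 h, the end of the feed, and feed rate over that standing X gives a reading of k = 0.840 /h. Under a steady feed over tf, f = [1 − exp(−k·tf)]/(k·tf) · exp(−k·(t − tf)).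

What does an error in each number cost? Larch is hotter than Sunday's flask, and Sunday's k already leaves it f = 2.22%, far below n, so in my rule an error in n passes into larch's L point for point. Elm is colder than Tuesday's flask, and Tuesday's k gives it c = 6.60%, under n. Birch's temperature lies between those of the two runs, and their constants put its c on both sides of its n of 0.600 equiv, so for birch I need k at 25 °C.

The two constants give an activation energy of 100 kJ/mol, hence k = 0.0838 /h for birch and c = 42.7%, the share of the charge consumed by the end. That is below n, so birch gets the leak, 2.16%. Elm, with c = 0.630%, gets 0.0318%. Larch, taking c as 1, gets 40.0%.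

The forecast names larch and gives 40% (34% to 45%) for larch, 2.5% (1% to 6%) for birch and 0.05% (0% to 0.5%) for elm, on the reading that “L only takes off once D is used up”; my birch figure stands lower and so does my elm figure.

The flasks end with L at 42.0% in larch, 3.04% in birch and 0.0200% in elm, so larch leads.

    X → Q (k = 0.0850 /h, Ea = 101 kJ/mol)
    Z + Q → L (k = 390 /M/h, Ea = 61.0 kJ/mol)
    G ⇌ Z, rate k3*(csat - [Z]) (kL = 2.00 /h)
    D → J (k = 1.90 × 10⁻⁴ /h, Ea = 107 kJ/mol)
    D + Q → E (k = 3000 /M/h, Ea = 54.0 kJ/mol)
    (constants at 25 °C)

Birch ends with X at 56.8%, so its consumed share stands at 43.2% beside my 42.7%, with 33% of its own D charge left. The neighbouring flask is birch with 0.150 equiv of D. Reckoned the same way, c stays 42.7%, now above n, and the overrun is 27.7%. In that neighbouring flask, X ends at 56.8%, D, the limiting reagent there, at 0%, and L at 27.4%.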